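**Retrosynthetic overview**

1. Numbering used: O1, C2 (methyl), C3 (aryl), O4, C4a, C5, C6 (allyl), C7, C8, C8a; ring A is the benzo ring, ring B the dioxane ring, ring C the trimethoxyphenyl ring; the target is the trans (2R,3R) isomer.
2. The C6–allyl bond is disconnected last (Suzuki–Miyaura allylation of the C6 chloride 15).
3. Ring B is disconnected at O1–C8a and, in the same operation, at O4–C4a: a domino aryne annulation joins 1,3,5-trichlorobenzene to the lithium alkoxide of the tert-butyl ether alcohol 7. Rings A and C are bought; ring B is the only ring made (step 5).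
4. Enabling feature: ring A carries O4 and O1 on the adjacent carbons C4a and C8a and its only carbon substituent on C6, para to C8a and meta to C4a. This is the pattern a 1,3,5-trihalobenzene leaves after two consecutive arynes: O4 ipso at a C–Cl, O1 on the C–H carbon between two chlorines, hydrogen in place of the second chlorine at C8, the third chlorine kept at C6.
5. The acyclic partner 7 takes C2 from methyl (R)-lactate and C3 from a Felkin–Anh reduction; O1 travels as a tert-butyl ether, which keeps it silent in the first aryne addition and is shed as isobutene in the ring closure.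

Key step: step 5

Remark: 3,4,5-trimethoxyphenylmagnesium bromide (4) is taken as the commercial THF solution; it can otherwise be made from 5-bromo-1,2,3-trimethoxybenzene and magnesium.

**Step 1**
Reactants: 1 methyl (R)-lactate
Product: 2 methyl (R)-2-tert-butoxypropanoate
Conditions: 2-methylpropene (excess), H2SO4 (cat.), CH2Cl2, 0 °C to 23 °C, sealed vessel
Reagents that add atoms: 2-methylpropene, CC(C)=C
Why: Acid-catalysed addition of the secondary hydroxyl to isobutene through the tert-butyl cation (tert-butyl ether formation) should leave the ester and the α-stereocentre of 1 untouched, so C2 of the target is already in place.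

**Step 2**
Reactants: 2 methyl (R)-2-tert-butoxypropanoate
Product: 3 (R)-2-tert-butoxy-N-methoxy-N-methylpropanamide
Conditions: MeNH(OMe)·HCl (1.5 equiv), i-PrMgCl (3.0 equiv), THF, −20 °C to 0 °C; then 1 M HCl
Reagents that add atoms: N,O-dimethylhydroxylamine hydrochloride, CNOC.Cl
Why: Aminolysis of the methyl ester by the chloromagnesium amide generated in the flask (Weinreb amide synthesis) should be fast at low temperature, where the α-alkoxy stereocentre is not deprotonated.

**Step 3**
Reactants: 3 (R)-2-tert-butoxy-N-methoxy-N-methylpropanamide; 4 3,4,5-trimethoxyphenylmagnesium bromide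
Product: 6 (R)-2-tert-butoxy-1-(3,4,5-trimethoxyphenyl)propan-1-one, via magnesium hemiaminal chelate 5 (not isolated)
Conditions: 4 (1.3 equiv, 0.5 M in THF), THF, 0 °C; then cold 1 M HCl
Reagents that add atoms: none
Why: Weinreb ketone synthesis: the aryl Grignard reagent adds once, the five-membered magnesium chelate 5 survives until the acidic quench and so prevents a second addition, and the α-stereocentre is not enolised under these conditions.

**Step 4**
Reactants: 6 (R)-2-tert-butoxy-1-(3,4,5-trimethoxyphenyl)propan-1-one
Product: 7 (1R,2R)-2-tert-butoxy-1-(3,4,5-trimethoxyphenyl)propan-1-ol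
Conditions: KBH(s-Bu)3 (1.3 equiv), THF, −78 °C; then NaOH, H2O2, 0 °C
Reagents that add atoms: none
Why: Felkin–Anh-controlled hydride addition to the α-alkoxy ketone: the bulky, poorly chelating tert-butoxy group stands anti to the incoming hindered borohydride (potassium counter-ion, no chelate), hydride passes the α-hydrogen, and the 1,2-syn alcohol with the new C1 centre (R) should result.

**Step 5**
Reactants: 7 (1R,2R)-2-tert-butoxy-1-(3,4,5-trimethoxyphenyl)propan-1-ol; 8 1,3,5-trichlorobenzene
Product: 15 (2R,3R)-6-chloro-2-methyl-3-(3,4,5-trimethoxyphenyl)-2,3-dihydro-1,4-benzodioxine, via lithium alkoxide 9 (not isolated), via 2,4,6-trichlorophenyllithium 10 (not isolated), via 3,5-dichlorobenzyne 11 (not isolated), via aryllithium adduct 12 (not isolated), via tethered chloroaryne 13 (not isolated), via oxonium zwitterion 14 (not isolated)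
Conditions: n-BuLi (1.0 equiv) on 7 and n-BuLi (1.2 equiv) on 8 (1.2 equiv), separately, THF, −78 °C; solutions combined at −78 °C (0.02 M), warmed slowly to −20 °C; then aq. NH4Cl
Reagents that add atoms: none
Why: Proposed new method: lithiation of 8 between two chlorines and loss of LiCl should give aryne 11, to which alkoxide 9 adds at the aryne carbon remote from the flanking C–Cl (the less hindered terminus, and the one that puts the carbanion next to the inductively stabilising chlorine), so that the benzylic oxygen sits on the future C4a and aryllithium 12 carries lithium on the future C8a with chlorine on C8; 12 then expels that chloride to give aryne 13 (C8a≡C8), the tert-butyl ether oxygen attacks C8a in the plane of the ring (6-exo-dig closure of ring B, the only mode the tether allows, since attack at C8 would need a meta bridge), and the C8 carbanion of zwitterion 14 removes a β-hydrogen of the tert-butyl group through a six-membered transition state, releasing isobutene and leaving 15. The closest known reaction types are the domino use of 2,6-dihaloaryl anions as 1,2-benzdiyne equivalents (as in the Hart terphenyl synthesis, where each carbanion formed by addition expels the next halide), aryne ring closures by tethered heteroatom nucleophiles, and the cleavage of ethers and tertiary amines by arynes through onium zwitterions and Hofmann-type β-elimination; using a tert-butyl ether as a traceless second oxygen nucleophile in such a domino is the untested element. No stereocentre is formed: C2 and C3 come unchanged from 7 because neither C–O bond at a stereocentre is broken. Two selectivities are needed, the order in which the two oxygens add and the site of the second aryne: the first is secured because only the benzylic oxygen is anionic while the other is a hindered ether that should react only intramolecularly, the second because aryne 13 is born from the carbanion of the first addition and not from a second deprotonation (which in an isolated 3,5-dichlorophenyl ether would be expected between the two chlorines), so the surviving chlorine ends on C6, para to O1. Generating both anions with n-BuLi keeps amines out of the flask, which could otherwise shuttle a proton onto 12 before it loses chloride.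

**Step 6**
Reactants: 15 (2R,3R)-6-chloro-2-methyl-3-(3,4,5-trimethoxyphenyl)-2,3-dihydro-1,4-benzodioxine
Product: 16 (2R,3R)-2-methyl-6-(prop-2-en-1-yl)-3-(3,4,5-trimethoxyphenyl)-2,3-dihydro-1,4-benzodioxine
Conditions: allylboronic acid pinacol ester (1.5 equiv), Pd(OAc)2 (3 mol %), 2-dicyclohexylphosphino-2′,4′,6′-triisopropylbiphenyl (XPhos, 6 mol %), K3PO4 (3 equiv), THF/H2O 10:1, 60 °C
Reagents that add atoms: allylboronic acid pinacol ester, C=CCB1OC(C)(C)C(C)(C)O1
Why: Suzuki–Miyaura cross-coupling: oxidative addition of the C6–Cl bond to zerovalent palladium carrying the bulky electron-rich biarylphosphine, transmetalation with the allylboronate and reductive elimination should give the allylarene, the mild temperature limiting migration of the double bond into conjugation; no stereocentre is touched.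

**Compound list**

1 | methyl (R)-lactate | C[C@@H](O)C(=O)OC | starting material
2 | methyl (R)-2-tert-butoxypropanoate | C[C@@H](OC(C)(C)C)C(=O)OC | intermediate
3 | (R)-2-tert-butoxy-N-methoxy-N-methylpropanamide | C[C@@H](OC(C)(C)C)C(=O)N(C)OC | intermediate
4 | 3,4,5-trimethoxyphenylmagnesium bromide | COc1cc([Mg]Br)cc(OC)c1OC | starting material
5 | bromomagnesium (2R)-2-tert-butoxy-1-[methoxy(methyl)amino]-1-(3,4,5-trimethoxyphenyl)propan-1-olate (magnesium hemiaminal chelate) | C[C@@H](OC(C)(C)C)C(O[Mg]Br)(N(C)OC)c1cc(OC)c(OC)c(OC)c1 | intermediate
6 | (R)-2-tert-butoxy-1-(3,4,5-trimethoxyphenyl)propan-1-one | C[C@@H](OC(C)(C)C)C(=O)c1cc(OC)c(OC)c(OC)c1 | intermediate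
7 | (1R,2R)-2-tert-butoxy-1-(3,4,5-trimethoxyphenyl)propan-1-ol | O[C@H](c1cc(OC)c(OC)c(OC)c1)[C@@H](C)OC(C)(C)C | intermediate
8 | 1,3,5-trichlorobenzene | Clc1cc(Cl)cc(Cl)c1 | starting material
9 | lithium (1R,2R)-2-tert-butoxy-1-(3,4,5-trimethoxyphenyl)propan-1-olate | [Li+].[O-][C@H](c1cc(OC)c(OC)c(OC)c1)[C@@H](C)OC(C)(C)C | intermediate
10 | 2,4,6-trichlorophenyllithium | [Li]c1c(Cl)cc(Cl)cc1Cl | intermediate
11 | 3,5-dichlorobenzyne (3,5-dichloro-1,2-didehydrobenzene) | ClC1=CC(Cl)=CC#C1 | intermediate
12 | {2,4-dichloro-6-[(1R,2R)-2-tert-butoxy-1-(3,4,5-trimethoxyphenyl)propoxy]phenyl}lithium | [Li]c1c(Cl)cc(Cl)cc1O[C@H](c1cc(OC)c(OC)c(OC)c1)[C@@H](C)OC(C)(C)C | intermediate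
13 | 3-[(1R,2R)-2-tert-butoxy-1-(3,4,5-trimethoxyphenyl)propoxy]-5-chloro-1,2-didehydrobenzene | C1#CC=C(Cl)C=C1O[C@H](c2cc(OC)c(OC)c(OC)c2)[C@@H](C)OC(C)(C)C | intermediate
14 | (2R,3R)-1-tert-butyl-6-chloro-2-methyl-3-(3,4,5-trimethoxyphenyl)-2,3-dihydro-1,4-benzodioxin-1-ium-8-ide | Clc1c[c-]c2c(c1)O[C@H](c1cc(OC)c(OC)c(OC)c1)[C@@H](C)[O+]2C(C)(C)C | intermediate
15 | (2R,3R)-6-chloro-2-methyl-3-(3,4,5-trimethoxyphenyl)-2,3-dihydro-1,4-benzodioxine | Clc1ccc2c(c1)O[C@H](c1cc(OC)c(OC)c(OC)c1)[C@@H](C)O2 | intermediate
16 | (2R,3R)-2-methyl-6-(prop-2-en-1-yl)-3-(3,4,5-trimethoxyphenyl)-2,3-dihydro-1,4-benzodioxine | C=CCc1ccc2c(c1)O[C@H](c1cc(OC)c(OC)c(OC)c1)[C@@H](C)O2 | target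

**Step count and risks**

Total steps: 6. Longest linear sequence: 6 steps (1, 2, 3, 6, 7, 15, 16).

Step 5 (key step, proposed new method). What may go wrong:
- capture of aryne 11 by aryllithium 10 or 12 instead of by alkoxide 9;
- proton transfer to 12 before it loses chloride, which stalls the sequence at the open aryl ether;
- interception of aryne 13 at its distal carbon by an intermolecular nucleophile faster than the hindered ether oxygen closes ring B;
- collapse of 14 by carbon–carbon bond formation instead of by loss of isobutene.

Fallback (known chemistry, same O1–C8a closure), setting out from 7: the sodium alkoxide (NaH, DMF, 0 to 60 °C) displaces fluoride from 1-bromo-4-chloro-2-fluorobenzene by nucleophilic aromatic substitution, with retention at the benzylic carbon because its C–O bond is untouched, to give 1-bromo-4-chloro-2-[(1R,2R)-2-tert-butoxy-1-(3,4,5-trimethoxyphenyl)propoxy]benzene F1. Cleavage of the tert-butyl ether with ZnBr2 in CH2Cl2 at 23 °C gives (1R,2R)-1-(2-bromo-5-chlorophenoxy)-1-(3,4,5-trimethoxyphenyl)propan-2-ol F2. Intramolecular palladium-catalysed C–O coupling at the C–Br bond (Pd(OAc)2, 2-(di-tert-butylphosphino)-1,1′-binaphthyl, Cs2CO3, toluene, 80 °C), which should leave the C–Cl bond alone, closes ring B and comes back to the route at 15.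

Step 6. What may go wrong: slow oxidative addition into the electron-rich C–Cl bond, protodeboronation of the allylboronate, and migration of the double bond into conjugation with ring A through a palladium hydride. Fallback with inverted polarity, setting out from 15: Miyaura borylation (B2pin2, Pd(OAc)2, XPhos, KOAc, 1,4-dioxane, 100 °C) gives (2R,3R)-2-methyl-6-(4,4,5,5-tetramethyl-1,3,2-dioxaborolan-2-yl)-3-(3,4,5-trimethoxyphenyl)-2,3-dihydro-1,4-benzodioxine F3. Suzuki–Miyaura coupling of F3 with allyl bromide (Pd(PPh3)4, K2CO3, THF/H2O, 50 °C), in which the allyl group enters as a π-allylpalladium electrophile, comes back to the route at 16.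

Step 4. What may go wrong: poor facial selectivity if a chelated transition state competes with the Felkin–Anh one. Fallback, setting out from 6: substrate control is replaced by catalyst control in a Noyori-type asymmetric transfer hydrogenation (RuCl(p-cymene)[(S,S)-TsDPEN], HCO2H/Et3N, 30 °C). The catalyst enantiomer that gives (S)-1-phenylethanol from acetophenone should deliver hydride to the face that here corresponds to (1R), and the path comes back to the route directly at 7; no new compound arises on it (F0).

**Further compounds**

F1 | step 5 | 1-bromo-4-chloro-2-[(1R,2R)-2-tert-butoxy-1-(3,4,5-trimethoxyphenyl)propoxy]benzene | Clc1ccc(Br)c(c1)O[C@H](c1cc(OC)c(OC)c(OC)c1)[C@@H](C)OC(C)(C)C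
F2 | step 5 | (1R,2R)-1-(2-bromo-5-chlorophenoxy)-1-(3,4,5-trimethoxyphenyl)propan-2-ol | Clc1ccc(Br)c(c1)O[C@H](c1cc(OC)c(OC)c(OC)c1)[C@@H](C)O
F3 | step 6 | (2R,3R)-2-methyl-6-(4,4,5,5-tetramethyl-1,3,2-dioxaborolan-2-yl)-3-(3,4,5-trimethoxyphenyl)-2,3-dihydro-1,4-benzodioxine | CC1(C)OB(OC1(C)C)c1ccc2c(c1)O[C@H](c1cc(OC)c(OC)c(OC)c1)[C@@H](C)O2
F0 | step 4 | none | none
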